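## Retrosynthetic overview

1. The last C–C bond made is C1′–C6. The quaternary epoxide carbon C6 of ring B is used as a carbanion (an oxiranyllithium, an α-oxygenated d1 reagent) and adds to the aldehyde carbon of the ring A (2Z,4E)-dienal. Both carbons are normally electrophilic. Only desilylation follows.
2. The oxiranyllithium comes from a p-tolylsulfinyl oxirane by sulfoxide–lithium exchange. Before that, the sulfinyl group is the only source of chirality for ring B (chelate-controlled epoxidation of a sulfinylquinone, then carbonyl reductions).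
3. The ring B carbocycle is the benzene ring of 4-bromo-2,5-dimethoxybenzaldehyde, dearomatised by oxidation to the quinone. Its oxirane is closed in step 14.
4. The dienal comes from Suzuki coupling of a ring A (E)-vinylboronate with (Z)-3-iodobut-2-en-1-ol, then allylic oxidation.
5. Ring A is formed first (step 2) by titanocene radical cyclisation of (R)-6,7-epoxygeranyl acetate, made by Shi epoxidation of geranyl acetate.

Assumption: ring B atoms are called C1 (epoxide CH), C2, C3, C4, C5 and C6 (quaternary epoxide carbon), the side-chain carbinol is C1′, and (1S,2R,5S)-menthyl (R)-p-toluenesulfinate and the D-fructose-derived Shi ketone are bought.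

## Route

Step 1
Reactants: 1 geranyl acetate
Product: 2 (R)-6,7-epoxygeranyl acetate [(2E)-5-[(2R)-3,3-dimethyloxiran-2-yl]-3-methylpent-2-en-1-yl acetate]
Conditions: Shi ketone (D-fructose-derived, 30 mol%), KHSO5 (as 2KHSO5·KHSO4·K2SO4), K2CO3, Bu4NHSO4 (cat.), aq. Na2B4O7 buffer, MeCN/CH2(OMe)2, 0 °C
Reagents that add atoms: potassium peroxymonosulfate, [K+].[O-]S(=O)(=O)OO
Why: Shi asymmetric epoxidation: the chiral dioxirane attacks only the electron-rich 6,7-alkene (the 2,3-alkene is deactivated by the allylic acetate) through a spiro transition state, and the D-fructose-derived ketone gives the (R)-epoxide that becomes the ring A carbinol.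

Step 2
Reactants: 2 (R)-6,7-epoxygeranyl acetate
Product: 4 [(1S,3R)-3-hydroxy-2,2-dimethyl-6-methylidenecyclohexyl]methyl acetate, via trimethylsilyl ether 3 (not isolated)
Conditions: Cp2TiCl2 (20 mol%), Mn dust, Me3SiCl, 2,4,6-collidine, THF, rt; then 1 M HCl
Reagents that add atoms: none
Why: Titanocene-catalysed radical epoxide-opening cyclisation (Nugent–RajanBabu type): Cp2TiCl (trivalent titanium) opens the oxirane at the tertiary carbon, the radical closes 6-endo through a chair transition state with the titanoxy and CH2OAc groups equatorial so that the retained (R)-carbinol fixes the new ring CH as (S) (cis), and a second titanium traps the tertiary radical and eliminates to the exocyclic alkene.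

Step 3
Reactants: 4 [(1S,3R)-3-hydroxy-2,2-dimethyl-6-methylidenecyclohexyl]methyl acetate
Product: 5 [(1S,3R)-2,2-dimethyl-6-methylidene-3-(triethylsilyloxy)cyclohexyl]methyl acetate
Conditions: Et3SiCl, imidazole, DMF, 0 °C to rt
Reagents that add atoms: chlorotriethylsilane, CC[Si](Cl)(CC)CC
Why: Standard silylation of the secondary alcohol, giving a triethylsilyl (TES) ether that survives the basic, oxidative and organometallic steps ahead and is removed by fluoride at the end; no stereocentre is touched.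

Step 4
Reactants: 5 [(1S,3R)-2,2-dimethyl-6-methylidene-3-(triethylsilyloxy)cyclohexyl]methyl acetate
Product: 6 [(1S,3R)-2,2-dimethyl-6-methylidene-3-(triethylsilyloxy)cyclohexyl]methanol
Conditions: K2CO3 (cat.), MeOH, rt
Reagents that add atoms: none
Why: Base-catalysed transesterification (methanolysis) removes the acetate as methyl acetate and leaves the silyl ether and both stereocentres untouched.

Step 5
Reactants: 6 [(1S,3R)-2,2-dimethyl-6-methylidene-3-(triethylsilyloxy)cyclohexyl]methanol
Product: 7 (1S,3R)-2,2-dimethyl-6-methylidene-3-(triethylsilyloxy)cyclohexane-1-carbaldehyde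
Conditions: Dess–Martin periodinane, NaHCO3, CH2Cl2, 0 °C to rt
Reagents that add atoms: none
Why: Dess–Martin oxidation under buffered, non-basic conditions gives the β,γ-unsaturated aldehyde without epimerising its α-stereocentre or moving the exocyclic alkene into conjugation.

Step 6
Reactants: 7 (1S,3R)-2,2-dimethyl-6-methylidene-3-(triethylsilyloxy)cyclohexane-1-carbaldehyde
Product: 8 2-[(E)-2-[(1S,3R)-2,2-dimethyl-6-methylidene-3-(triethylsilyloxy)cyclohexyl]ethenyl]-4,4,5,5-tetramethyl-1,3,2-dioxaborolane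
Conditions: CrCl2 (8 equiv), Cl2CHB(pin), LiI (additive), THF, rt
Reagents that add atoms: 2-(dichloromethyl)-4,4,5,5-tetramethyl-1,3,2-dioxaborolane, ClC(Cl)B1OC(C)(C)C(C)(C)O1
Why: Takai–Utimoto olefination: the gem-dichromium species formed from Cl2CHB(pin) and CrCl2 (divalent chromium) adds to the aldehyde and eliminates to the (E)-alkenylboronate under neutral conditions that do not epimerise the aldehyde.

Step 7
Reactants: 9 but-2-yn-1-ol
Product: 11 (2Z)-3-iodobut-2-en-1-ol, via cyclic sodium vinylalanate 10 (not isolated)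
Conditions: NaAlH2(OCH2CH2OCH3)2, Et2O, 0 °C to rt; then I2, THF, −78 to 0 °C; H2O
Reagents that add atoms: iodine, [I][I]
Why: Hydroxyl-directed trans-hydroalumination of the propargylic alcohol puts aluminium on C3 cis to the CH2O group in a five-membered alanate, and iodinolysis with retention gives the (Z)-vinyl iodide.

Step 8
Reactants: 8 ring A (E)-vinylboronate; 11 (2Z)-3-iodobut-2-en-1-ol
Product: 12 (2Z,4E)-5-[(1S,3R)-2,2-dimethyl-6-methylidene-3-(triethylsilyloxy)cyclohexyl]-3-methylpenta-2,4-dien-1-ol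
Conditions: Pd(PPh3)4 (5 mol%), aq. K3PO4, THF, 45 °C
Reagents that add atoms: none
Why: Suzuki–Miyaura coupling (zerovalent palladium) goes with retention at both sp2 carbons, so the (E)-boronate and the (Z)-iodide give the (2Z,4E)-diene.

Step 9
Reactants: 12 (2Z,4E)-dienol
Product: 13 (2Z,4E)-5-[(1S,3R)-2,2-dimethyl-6-methylidene-3-(triethylsilyloxy)cyclohexyl]-3-methylpenta-2,4-dienal
Conditions: MnO2, CH2Cl2, rt, dark
Reagents that add atoms: none
Why: MnO2 oxidises only the allylic primary alcohol, and the (2Z) geometry is kept when the oxidation is run at room temperature in the dark.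

Step 10
Reactants: 14 4-bromo-2,5-dimethoxybenzaldehyde
Product: 15 (4-bromo-2,5-dimethoxyphenyl)methanol
Conditions: NaBH4, MeOH, 0 °C
Reagents that add atoms: none
Why: Simple hydride reduction of the aryl aldehyde to the benzylic alcohol that becomes the C3 hydroxymethyl group; no stereocentre is formed.

Step 11
Reactants: 15 (4-bromo-2,5-dimethoxyphenyl)methanol
Product: 16 [(4-bromo-2,5-dimethoxyphenyl)methoxy](tert-butyl)diphenylsilane
Conditions: t-BuPh2SiCl, imidazole, DMF, rt
Reagents that add atoms: tert-butyl(chloro)diphenylsilane, CC(C)(C)[Si](Cl)(c1ccccc1)c1ccccc1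
Why: Silylation of the primary alcohol as the tert-butyldiphenylsilyl (TBDPS) ether, chosen because it survives (NH4)2Ce(NO3)6, hydride and t-BuLi yet is still cleaved by fluoride.

Step 12
Reactants: 16 [(4-bromo-2,5-dimethoxyphenyl)methoxy](tert-butyl)diphenylsilane
Product: 18 tert-butyl({2,5-dimethoxy-4-[(R)-4-methylbenzenesulfinyl]phenyl}methoxy)diphenylsilane, via arylmagnesium bromide 17 (not isolated)
Conditions: Mg turnings, THF, 50 °C; then added to (1S,2R,5S)-menthyl (R)-p-toluenesulfinate, toluene, 0 °C; H2O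
Reagents that add atoms: (1S,2R,5S)-menthyl (R)-4-methylbenzenesulfinate, Cc1ccc(cc1)[S@](=O)O[C@@H]1[C@@H](C(C)C)CC[C@H](C)C1
Why: Andersen sulfoxide synthesis: the aryl Grignard displaces menthoxide with inversion at sulfur, so the (R)-sulfinate gives the (R)-diaryl sulfoxide as a single enantiomer.

Step 13
Reactants: 18 (R)-aryl p-tolyl sulfoxide
Product: 19 2-({[tert-butyl(diphenyl)silyl]oxy}methyl)-5-[(R)-4-methylbenzenesulfinyl]cyclohexa-2,5-diene-1,4-dione
Conditions: (NH4)2Ce(NO3)6 (2.5 equiv), MeCN/H2O, 0 °C to rt, 20 min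
Reagents that add atoms: water, O
Why: Oxidative demethylation of the hydroquinone dimethyl ether by tetravalent cerium (arene radical cation, ipso attack of water, loss of methanol) gives the sulfinylquinone without touching sulfur or the silyl ether.

Step 14
Reactants: 19 (R)-sulfinylquinone
Product: 20 (1R,6S)-4-({[tert-butyl(diphenyl)silyl]oxy}methyl)-1-[(R)-4-methylbenzenesulfinyl]-7-oxabicyclo[4.1.0]hept-3-ene-2,5-dione
Conditions: ZnBr2 (1.1 equiv), THF, 0 °C; then t-BuOOLi (from t-BuOOH and n-BuLi, 1.2 equiv), −78 to −40 °C; H2O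
Reagents that add atoms: tert-butyl hydroperoxide (used as its lithium salt), CC(C)(C)OO
Why: Proposed new method: Weitz–Scheffer-type nucleophilic epoxidation in which ZnBr2 locks the sulfinyl oxygen and the C5 carbonyl in a planar chelate, the peroxide anion adds to C1 (β to both C5=O and sulfur, so the most electrophilic position) from the face opposite the p-tolyl group, and the α-sulfinyl enolate closes the oxirane by expelling tert-butoxide, which sets C6 and C1 as in the target; the closest known reactions are chelate-controlled conjugate additions to 2-(arylsulfinyl)enones and lithium tert-butyl peroxide epoxidation of vinyl sulfoxides and of quinones.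

Step 15
Reactants: 20 sulfinyl epoxy-enedione
Product: 21 (1S,2S,5R,6S)-4-({[tert-butyl(diphenyl)silyl]oxy}methyl)-1-[(R)-4-methylbenzenesulfinyl]-7-oxabicyclo[4.1.0]hept-3-ene-2,5-diol
Conditions: ZnBr2 (1.2 equiv), THF, rt; then (i-Bu)2AlH (3 equiv), −78 °C; aq. potassium sodium tartrate
Reagents that add atoms: none
Why: Two 1,2-reductions in one pot: at C5 (chelation-controlled β-keto sulfoxide reduction) zinc ties the sulfinyl oxygen to the C5 carbonyl so external hydride enters anti to the p-tolyl group on the epoxide face, and at C2 (epoxide-directed reduction of an α,β-epoxy ketone) hydride is delivered from aluminium bound to the oxirane oxygen, so both new hydroxyls lie anti to the oxirane and cis to each other.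

Step 16
Reactants: 21 sulfinyl epoxy diol
Product: 22 (1R,2S,5R,6S)-2,5-bis{[tert-butyl(dimethyl)silyl]oxy}-4-({[tert-butyl(diphenyl)silyl]oxy}methyl)-1-[(R)-4-methylbenzenesulfinyl]-7-oxabicyclo[4.1.0]hept-3-ene
Conditions: t-BuMe2SiOTf (3 equiv), 2,6-lutidine, CH2Cl2, −78 to 0 °C
Reagents that add atoms: tert-butyldimethylsilyl trifluoromethanesulfonate, CC(C)(C)[Si](C)(C)OS(=O)(=O)C(F)(F)F
Why: Silyl triflate silylation protects both hindered secondary alcohols as tert-butyldimethylsilyl (TBS) ethers, and the bulky groups are chosen so that they do not migrate to the neighbouring carbanion in the next step.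

Step 17
Reactants: 22 bis-TBS sulfinyl oxirane; 13 (2Z,4E)-dienal
Product: 24 (1S,2Z,4E)-1-[(1S,2S,5R,6S)-2,5-bis{[tert-butyl(dimethyl)silyl]oxy}-4-({[tert-butyl(diphenyl)silyl]oxy}methyl)-7-oxabicyclo[4.1.0]hept-3-en-1-yl]-5-[(1S,3R)-2,2-dimethyl-6-methylidene-3-(triethylsilyloxy)cyclohexyl]-3-methylpenta-2,4-dien-1-ol, via oxiranyllithium 23 (not isolated)
Conditions: t-BuLi (1.1 equiv), THF, −100 °C, 5 min; then 13 (1.3 equiv), −100 to −78 °C; H2O
Reagents that add atoms: none
Why: Sulfoxide–lithium exchange then carbonyl addition: t-BuLi attacks sulfur and expels the configurationally stable oxiranyllithium 23 (an α-oxygenated carbanion, so the normally electrophilic epoxide carbon C6 attacks the normally electrophilic aldehyde carbon), which reacts with retention at C6, and C1′ is set (S) in a lithium-bridged transition state (Li between the oxirane oxygen and the aldehyde oxygen) with the dienyl group turned away from the C5 silyl ether toward the C1–H side.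

Step 18
Reactants: 24 tetrasilyl ether
Product: 25 target, (1R,2S,5R,6S)-1-[(1S,2Z,4E)-1-hydroxy-5-[(1S,3R)-3-hydroxy-2,2-dimethyl-6-methylidenecyclohexyl]-3-methylpenta-2,4-dien-1-yl]-4-(hydroxymethyl)-7-oxabicyclo[4.1.0]hept-3-ene-2,5-diol
Conditions: Bu4NF (6 equiv), AcOH (6 equiv), THF, 0 °C to rt
Reagents that add atoms: none
Why: Fluoride-mediated desilylation buffered with acetic acid removes the TES, both TBS and the TBDPS groups in one operation without base-induced epoxide migration or acid ionisation of the dienylic alcohol; no stereocentre is touched.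

## Compound list

1 | geranyl acetate, (2E)-3,7-dimethylocta-2,6-dien-1-yl acetate | CC(=O)OC/C=C(\C)CCC=C(C)C | starting material
2 | (2E)-5-[(2R)-3,3-dimethyloxiran-2-yl]-3-methylpent-2-en-1-yl acetate | CC(=O)OC/C=C(\C)CC[C@H]1OC1(C)C | intermediate
3 | [(1S,3R)-2,2-dimethyl-6-methylidene-3-(trimethylsilyloxy)cyclohexyl]methyl acetate | C=C1CC[C@@H](O[Si](C)(C)C)C(C)(C)[C@H]1COC(C)=O | intermediate
4 | [(1S,3R)-3-hydroxy-2,2-dimethyl-6-methylidenecyclohexyl]methyl acetate | C=C1CC[C@@H](O)C(C)(C)[C@H]1COC(C)=O | intermediate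
5 | [(1S,3R)-2,2-dimethyl-6-methylidene-3-(triethylsilyloxy)cyclohexyl]methyl acetate | C=C1CC[C@@H](O[Si](CC)(CC)CC)C(C)(C)[C@H]1COC(C)=O | intermediate
6 | [(1S,3R)-2,2-dimethyl-6-methylidene-3-(triethylsilyloxy)cyclohexyl]methanol | C=C1CC[C@@H](O[Si](CC)(CC)CC)C(C)(C)[C@H]1CO | intermediate
7 | (1S,3R)-2,2-dimethyl-6-methylidene-3-(triethylsilyloxy)cyclohexane-1-carbaldehyde | C=C1CC[C@@H](O[Si](CC)(CC)CC)C(C)(C)[C@H]1C=O | intermediate
8 | 2-[(E)-2-[(1S,3R)-2,2-dimethyl-6-methylidene-3-(triethylsilyloxy)cyclohexyl]ethenyl]-4,4,5,5-tetramethyl-1,3,2-dioxaborolane | C=C1CC[C@@H](O[Si](CC)(CC)CC)C(C)(C)[C@H]1/C=C/B1OC(C)(C)C(C)(C)O1 | intermediate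
9 | but-2-yn-1-ol | CC#CCO | starting material
10 | sodium 2,2-bis(2-methoxyethoxy)-3-methyl-2,5-dihydro-1,2-oxaluminol-2-uide (cyclic vinylalanate) | [Na+].CC1=CCO[Al-]1(OCCOC)OCCOC | intermediate
11 | (2Z)-3-iodobut-2-en-1-ol | C/C(I)=C/CO | intermediate
12 | (2Z,4E)-5-[(1S,3R)-2,2-dimethyl-6-methylidene-3-(triethylsilyloxy)cyclohexyl]-3-methylpenta-2,4-dien-1-ol | C=C1CC[C@@H](O[Si](CC)(CC)CC)C(C)(C)[C@H]1/C=C/C(C)=C\CO | intermediate
13 | (2Z,4E)-5-[(1S,3R)-2,2-dimethyl-6-methylidene-3-(triethylsilyloxy)cyclohexyl]-3-methylpenta-2,4-dienal | C=C1CC[C@@H](O[Si](CC)(CC)CC)C(C)(C)[C@H]1/C=C/C(C)=C\C=O | intermediate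
14 | 4-bromo-2,5-dimethoxybenzaldehyde | COc1cc(C=O)c(OC)cc1Br | starting material
15 | (4-bromo-2,5-dimethoxyphenyl)methanol | COc1cc(CO)c(OC)cc1Br | intermediate
16 | [(4-bromo-2,5-dimethoxyphenyl)methoxy](tert-butyl)diphenylsilane | COc1cc(CO[Si](c2ccccc2)(c2ccccc2)C(C)(C)C)c(OC)cc1Br | intermediate
17 | [4-({[tert-butyl(diphenyl)silyl]oxy}methyl)-2,5-dimethoxyphenyl]magnesium bromide | COc1cc(CO[Si](c2ccccc2)(c2ccccc2)C(C)(C)C)c(OC)cc1[Mg]Br | intermediate
18 | tert-butyl({2,5-dimethoxy-4-[(R)-4-methylbenzenesulfinyl]phenyl}methoxy)diphenylsilane | Cc1ccc(cc1)[S@@](=O)c1cc(OC)c(CO[Si](c2ccccc2)(c2ccccc2)C(C)(C)C)cc1OC | intermediate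
19 | 2-({[tert-butyl(diphenyl)silyl]oxy}methyl)-5-[(R)-4-methylbenzenesulfinyl]cyclohexa-2,5-diene-1,4-dione | Cc1ccc(cc1)[S@@](=O)C1=CC(=O)C(CO[Si](c2ccccc2)(c2ccccc2)C(C)(C)C)=CC1=O | intermediate
20 | (1R,6S)-4-({[tert-butyl(diphenyl)silyl]oxy}methyl)-1-[(R)-4-methylbenzenesulfinyl]-7-oxabicyclo[4.1.0]hept-3-ene-2,5-dione | Cc1ccc(cc1)[S@@](=O)[C@]12O[C@H]1C(=O)C(CO[Si](c3ccccc3)(c3ccccc3)C(C)(C)C)=CC2=O | intermediate
21 | (1S,2S,5R,6S)-4-({[tert-butyl(diphenyl)silyl]oxy}methyl)-1-[(R)-4-methylbenzenesulfinyl]-7-oxabicyclo[4.1.0]hept-3-ene-2,5-diol | Cc1ccc(cc1)[S@@](=O)[C@]12O[C@H]1[C@H](O)C(CO[Si](c3ccccc3)(c3ccccc3)C(C)(C)C)=C[C@@H]2O | intermediate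
22 | (1R,2S,5R,6S)-2,5-bis{[tert-butyl(dimethyl)silyl]oxy}-4-({[tert-butyl(diphenyl)silyl]oxy}methyl)-1-[(R)-4-methylbenzenesulfinyl]-7-oxabicyclo[4.1.0]hept-3-ene | Cc1ccc(cc1)[S@@](=O)[C@]12O[C@H]1[C@H](O[Si](C)(C)C(C)(C)C)C(CO[Si](c3ccccc3)(c3ccccc3)C(C)(C)C)=C[C@@H]2O[Si](C)(C)C(C)(C)C | intermediate
23 | [(1S,2S,5R,6S)-2,5-bis{[tert-butyl(dimethyl)silyl]oxy}-4-({[tert-butyl(diphenyl)silyl]oxy}methyl)-7-oxabicyclo[4.1.0]hept-3-en-1-yl]lithium | [Li][C@]12O[C@H]1[C@H](O[Si](C)(C)C(C)(C)C)C(CO[Si](c3ccccc3)(c3ccccc3)C(C)(C)C)=C[C@@H]2O[Si](C)(C)C(C)(C)C | intermediate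
24 | (1S,2Z,4E)-1-[(1S,2S,5R,6S)-2,5-bis{[tert-butyl(dimethyl)silyl]oxy}-4-({[tert-butyl(diphenyl)silyl]oxy}methyl)-7-oxabicyclo[4.1.0]hept-3-en-1-yl]-5-[(1S,3R)-2,2-dimethyl-6-methylidene-3-(triethylsilyloxy)cyclohexyl]-3-methylpenta-2,4-dien-1-ol | C=C1CC[C@@H](O[Si](CC)(CC)CC)C(C)(C)[C@H]1/C=C/C(C)=C\[C@H](O)[C@]12O[C@H]1[C@H](O[Si](C)(C)C(C)(C)C)C(CO[Si](c3ccccc3)(c3ccccc3)C(C)(C)C)=C[C@@H]2O[Si](C)(C)C(C)(C)C | intermediate
25 | (1R,2S,5R,6S)-1-[(1S,2Z,4E)-1-hydroxy-5-[(1S,3R)-3-hydroxy-2,2-dimethyl-6-methylidenecyclohexyl]-3-methylpenta-2,4-dien-1-yl]-4-(hydroxymethyl)-7-oxabicyclo[4.1.0]hept-3-ene-2,5-diol | C=C1CC[C@@H](O)C(C)(C)[C@H]1/C=C/C(C)=C\[C@H](O)[C@]12O[C@H]1[C@H](O)C(CO)=C[C@@H]2O | target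

## Step count and risks

Total steps: 18. Longest linear sequence: 10 steps (steps 1–6, 8, 9, 17, 18, from geranyl acetate); the ring B branch is 9 steps (steps 10–18).

The three steps most likely to fail:

Step 17. The oxiranyllithium 23 may decompose as a carbenoid, may pick up a silyl group from the C2 oxygen, or may deprotonate the γ-methyl of 13, and the C1′ selectivity rests on an untested transition-state model. The fallback sets C1′ by ketone reduction instead of by the C–C bond formation. It sets out from 24 obtained as a mixture with its C1′ epimer. The mixture is oxidised with Dess–Martin periodinane to the dienyl epoxy ketone F1. F1 is reduced under Luche conditions (NaBH4, CeCl3·7H2O, MeOH, −78 °C), which reduce α,β-epoxy ketones to the anti (erythro) epoxy alcohol, the relative configuration needed here. The route is rejoined at 24.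

Step 14. The peroxide may attack the sulfinyl-bearing carbon (loss of the auxiliary), may oxidise sulfur, or may show poor facial selectivity if the zinc chelate is not the reacting species. The fallback takes stereocontrol away from the auxiliary and gives it to an external catalyst. It sets out from 19 and uses a Weitz–Scheffer epoxidation under chiral phase transfer (aq. NaOCl, toluene, an N-(9-anthracenylmethyl) cinchona ammonium bromide, with the pseudo-enantiomer chosen to match the sulfoxide). It comes back at 20 and makes no new compound (F0).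

Step 15. At C5 an aluminium hydride bound to the sulfinyl oxygen could deliver hydride from the wrong face, and zinc could also perturb the epoxide-directed reduction at C2. The fallback reduces the two carbonyls separately, each under one control element. It sets out from 20. (i-Bu)2AlH alone (1.05 equiv, −78 °C) reduces only the unhindered C2 carbonyl, with hydride delivered from the oxirane face, to give the C2 hydroxy C5 ketone F2. F2 is then treated on its own with ZnBr2 followed by (i-Bu)2AlH, so that the C5 carbonyl is reduced purely under sulfoxide chelate control. The route is rejoined at 21.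

## Further compounds

F1 | step 17 | (2Z,4E)-1-[(1S,2S,5R,6S)-2,5-bis{[tert-butyl(dimethyl)silyl]oxy}-4-({[tert-butyl(diphenyl)silyl]oxy}methyl)-7-oxabicyclo[4.1.0]hept-3-en-1-yl]-5-[(1S,3R)-2,2-dimethyl-6-methylidene-3-(triethylsilyloxy)cyclohexyl]-3-methylpenta-2,4-dien-1-one | C=C1CC[C@@H](O[Si](CC)(CC)CC)C(C)(C)[C@H]1/C=C/C(C)=C\C(=O)[C@]12O[C@H]1[C@H](O[Si](C)(C)C(C)(C)C)C(CO[Si](c3ccccc3)(c3ccccc3)C(C)(C)C)=C[C@@H]2O[Si](C)(C)C(C)(C)C
F2 | step 15 | (1R,5R,6S)-4-({[tert-butyl(diphenyl)silyl]oxy}methyl)-5-hydroxy-1-[(R)-4-methylbenzenesulfinyl]-7-oxabicyclo[4.1.0]hept-3-en-2-one | Cc1ccc(cc1)[S@@](=O)[C@]12O[C@H]1[C@H](O)C(CO[Si](c3ccccc3)(c3ccccc3)C(C)(C)C)=CC2=O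
F0 | step 14 | none | none
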